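You cannot hold this charge in solution as starting material, since the 0.18 M of solid substrate is more than the 0.14 M the solution takes.

solid substrate 0.18 M; time 40 min

    starting material → decomposition product (k1 = 8.0 × 10⁻⁷ s⁻¹)
    solid substrate ⇌ starting material, rate k2*(cs2 - [starting material]) while solid is left; crystals form when [starting material] > cs2 (cs2 = 0.14 M, k2 = 1.4 × 10⁻⁴ s⁻¹)
    starting material ⇌ target (K3 = 3.3, k3 = 4.6 × 10⁻⁴ s⁻¹)
    starting material ⇌ isomer of the product (K4 = 53, k4 = 1.0 × 10⁻⁴ s⁻¹)
    starting material ⇌ third isomer (K5 = 0.53, k5 = 1.8 × 10⁻⁴ s⁻¹)

- which holds at 40 min: what has brought the reaction to rest, or that it has not come to rest (for what has run out or reacted, a solid counts together with what of it has only dissolved) (forward and back rates have come level / it is still moving / all of the solid substrate has reacted)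
- part of the solid substrate that has turned into other species by 40 min (what has only dissolved does not count)
- the target standing at 40 min, as a percentage of the solid substrate charged

- given per volume of solution although it is solid: solid substrate
- at the start none of the solid substrate is in solution
- what has only dissolved of solid substrate counts as not reacted
- the reaction counts as stopped when no species that holds the solid substrate changes by six tenths of a point or more over the second half of the time
- run time (flask): 40 min

Yet room is not the trouble. Reckon what leaves the solid in 40 min if the solution stays empty, a zero-order feed:

ceiling = dissolution coefficient × solubility × time = 0.0470 M

That is the dissolving ceiling, the amount that leaves the solid if the solution stays empty. The solution could take 77.8% of the charge, yet the ceiling is 26.1% of it, less than the solution could take. Both numbers hold: one is a capacity, the other a rate times a time.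

Dissolved starting material narrows the gap, but it stays far below solubility because its forward drains together outrun the dissolution coefficient. So compute just the correction, ignoring the ways back:

approach constant = drains + dissolution coefficient = 0.0528 min⁻¹, so time scale = 18.9 min

plateau = 0.0223 M, mean over the run = 0.0130 M

correction = dissolution coefficient × mean × time = 0.00437 M

left the solid = 0.0427 M, or 23.7% of the charge

Solid therefore remains, and I judge the flask still moving. My reckoning stops there, with no figure for the target.

The forecast says it is still moving, with 11.7% converted and 7.4% target: “so it stays far below the solubility”.

The simulation gives it is still moving, 11.6% converted and 7.38% target, with solid substrate at 76.4%.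

Now take the neighbour flask with 0.045 M of solid substrate, time held. The same ceiling is more than that charge, at 104% of it, and the same correction brings it to 94.9%. The neighbour flask shows solid substrate at 5.70%, so 94.3% has left the solid, and 46.6% has converted. Its target stands at 29.5% of its charge, which is 0.0133 M, against 0.0133 M in the first flask.

(All constants stand for no real mixture; the flask was simulated.)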